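The route rests on cleaving the O1–C6 bond of lactone ring A. C6 is at once the carbinol carbon of ring A and the γ-carbon of the 4-hydroxystyryl unit, so dehydrogenation of that phenol through a vinylogous quinone methide makes C6 electrophilic. In one operation the tethered C2 carboxylic acid then closes ring A and sets the quaternary C6 stereocentre cis to C5. The precursor is a tetrasubstituted cyclobutane seco acid (C5 methoxyacrylic acid, C6 styryl with C6–H, C7 aryl, C8 methoxypyranone) with both phenols free, assembled from a trans-cyclobutane-1,3-dicarboxylate by two amide-directed C–H couplings. No phenol needs a mask, so the key step ends the synthesis.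

Key step: step 15

Remark on the chemistry: labels follow the target (ring A = O1–C2(=O)–C3=C4(OMe)–C5–C6; cyclobutane = C5–C6–C8–C7); the seco acid carries its styryl group cis to the C5 side chain, as the C5-amide-directed alkenylation delivers it, which has no consequence because C6 becomes planar in step 15; the achiral starting monoester is taken as its trans isomer; the ligand antipode that arylates the pro-C7 methylene is assumed for step 3 and its mirror image for step 6 (they are exchanged if the sense of induction is the opposite).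

Step 1
Reactants: 1 trans-3-(methoxycarbonyl)cyclobutane-1-carboxylic acid; 2 2,3,5,6-tetrafluoro-4-(trifluoromethyl)aniline
Product: 4 methyl trans-3-{[2,3,5,6-tetrafluoro-4-(trifluoromethyl)phenyl]carbamoyl}cyclobutane-1-carboxylate (amide on C5; ester on C8), via acid chloride 3 (not isolated)
Conditions: (COCl)2, DMF (cat.), CH2Cl2, 0 °C to rt; then 2, toluene, 110 °C
Reagents that add atoms: none
Why: Acid chloride formation and N-acylation of the weakly nucleophilic polyfluoroaniline install the acidic anilide that directs both later C–H couplings; the trans-1,3 relationship is carried over and no stereocentre is formed.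

Step 2
Reactants: 5 4-iodophenol
Product: 6 (4-iodophenoxy)tri(propan-2-yl)silane
Conditions: iPr3SiCl, imidazole, DMF, rt
Reagents that add atoms: chlorotri(propan-2-yl)silane, CC(C)[Si](Cl)(C(C)C)C(C)C
Why: Imidazole-promoted silylation of the phenol gives a bulky aryl silyl ether that should withstand the later silver, hydroxide, enolate and acid steps.

Step 3
Reactants: 4 methyl trans-3-{[2,3,5,6-tetrafluoro-4-(trifluoromethyl)phenyl]carbamoyl}cyclobutane-1-carboxylate; 6 (4-iodophenoxy)tri(propan-2-yl)silane
Product: 7 C7-arylated amide (4-(triisopropylsilyloxy)phenyl on C7 cis to the C5 amide; C8 ester trans to both; C6 still CH2)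
Conditions: Pd(OAc)2 (10 mol%), chiral N-acetyl aminomethyl-oxazoline ligand L (20 mol%), Ag2CO3, tert-amyl alcohol, 80 °C
Reagents that add atoms: none
Why: Amide-directed, ligand-controlled desymmetrising C(sp3)–H arylation through a divalent/tetravalent palladium cycle: the chiral ligand selects one of the two enantiotopic methylene groups (fixing the absolute configuration of C5, C7 and C8 in one event), cyclopalladation on the amide face places the aryl group cis to the amide, and the mismatched second methylene should resist double arylation.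

Step 4
Reactants: 8 4-hydroxybenzaldehyde
Product: 9 4-[tri(propan-2-yl)silyloxy]benzaldehyde
Conditions: iPr3SiCl, imidazole, DMF, rt
Reagents that add atoms: chlorotri(propan-2-yl)silane, CC(C)[Si](Cl)(C(C)C)C(C)C
Why: Silylation of the phenol as in step 2, so that both phenols carry the same robust group and can be released together.

Step 5
Reactants: 9 4-[tri(propan-2-yl)silyloxy]benzaldehyde
Product: 10 (E)-1-(2-iodoethenyl)-4-[tri(propan-2-yl)silyloxy]benzene
Conditions: CrCl2, CHI3, THF, 0 °C to rt
Reagents that add atoms: iodoform, IC(I)I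
Why: Takai iodo-olefination, in which the geminal dichromium species from CHI3 and CrCl2 adds to the aryl aldehyde and eliminates to the E-alkenyl iodide.

Step 6
Reactants: 7 C7-arylated amide; 10 (E)-1-(2-iodoethenyl)-4-[tri(propan-2-yl)silyloxy]benzene
Product: 11 C6-alkenylated amide ((E)-4-(triisopropylsilyloxy)styryl on C6; C5/C6/C7 substituents all cis; C8 ester trans)
Conditions: Pd(OAc)2 (10 mol%), ent-L (20 mol%), AgOAc, tert-amyl alcohol, 80 °C
Reagents that add atoms: none
Why: Second amide-directed C(sp3)–H activation at the remaining cis C6–H and coupling with the alkenyl iodide with retention of the E geometry (C–H alkenylation); the antipodal ligand is matched to this methylene and the styryl group enters cis to C5, a configuration that step 15 erases.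

Step 7
Reactants: 11 C6-alkenylated amide
Product: 14 C5 carboxylic acid (C6 styryl; C7 aryl; C8 CO2Me unchanged), via N-Boc imide 12 (not isolated), via peroxy acid 13 (not isolated)
Conditions: Boc2O, DMAP, MeCN, 50 °C; then LiOH, H2O2, THF/H2O, 0 °C; Na2SO3; HCl to pH 3
Reagents that add atoms: hydrogen peroxide, OO
Why: N-Boc activation turns the electron-poor anilide into an imide that lithium hydroperoxide should cleave at the acyl carbonyl much faster than it attacks the methyl ester (activated-amide hydrolysis, sulfite reducing the peroxy acid), under cold, weakly basic conditions that should not enolise the congested C5 centre.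

Step 8
Reactants: 14 C5 carboxylic acid
Product: 16 2-(trimethylsilyl)ethyl β-keto ester (C5–C(=O)–CH2–CO2CH2CH2SiMe3), via acyl Meldrum's acid 15 (not isolated)
Conditions: Meldrum's acid, EDC·HCl, DMAP, CH2Cl2, 0 °C to rt; then Me3SiCH2CH2OH, toluene, 80 °C
Reagents that add atoms: Meldrum's acid (2,2-dimethyl-1,3-dioxane-4,6-dione), CC1(C)OC(=O)CC(=O)O1; 2-(trimethylsilyl)ethanol, C[Si](C)(C)CCO
Why: Carbodiimide-mediated C-acylation of Meldrum's acid and thermal loss of acetone and CO2 through an acylketene trapped by the alcohol (Meldrum's acid β-keto ester synthesis) extend C5 by the C3–C2 unit without a base able to enolise toward C5.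

Step 9
Reactants: 16 2-(trimethylsilyl)ethyl β-keto ester
Product: 17 2-(trimethylsilyl)ethyl (E)-3-methoxyacrylate (ester carbonyl cis to C5 across C3=C4)
Conditions: HC(OMe)3, H2SO4 (cat.), rt
Reagents that add atoms: trimethyl orthoformate, COC(OC)OC
Why: Acid-catalysed ketalisation by the orthoester and loss of methanol should give the conjugated enol ether as its thermodynamic E isomer (ester trans to OMe, hence cis to C5 as lactonisation requires), with enolisation directed to the more acidic C3 methylene and away from C5.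

Step 10
Reactants: 17 2-(trimethylsilyl)ethyl (E)-3-methoxyacrylate
Product: 18 C8 carboxylic acid
Conditions: LiOH·H2O, THF/H2O, 0 °C to rt; HCl to pH 4
Reagents that add atoms: lithium hydroxide, [Li+].[OH-]
Why: Saponification of the saturated C8 methyl ester should be selective because the 3-methoxyacrylate ester is a deactivated vinylogous carbonate and aryl triisopropylsilyl ethers are slow to cleave with cold LiOH; C8 already holds its thermodynamically preferred trans arrangement.

Step 11
Reactants: 18 C8 carboxylic acid; 19 2,2,6-trimethyl-4H-1,3-dioxin-4-one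
Product: 22 keto-dioxinone (C8–C(=O)–CH2–dioxinone), via acyl imidazole 20 (not isolated), via lithium dienolate 21 (not isolated)
Conditions: 18, CDI, THF, rt; 19, LiN(SiMe3)2, THF, −78 °C; combine, −78 to −40 °C; NH4Cl
Reagents that add atoms: none
Why: Crossed Claisen-type γ-acylation of the dioxinone dienolate by the acyl imidazole; excess dienolate absorbs the imidazole N–H and the acidic product, and it is too weak a base to remove the C5–H of the methoxyacrylate.

Step 12
Reactants: 22 keto-dioxinone
Product: 24 4-hydroxy-2-pyranone (C8 bears 4-hydroxy-2-oxo-2H-pyran-6-yl), via acylketene 23 (not isolated)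
Conditions: toluene, 110 °C
Reagents that add atoms: none
Why: Thermal retro-[4+2] loss of acetone gives an acylketene that the enol of the C8 ketone captures to form the pyranone ring (dioxinone-to-pyranone annulation).

Step 13
Reactants: 24 4-hydroxy-2-pyranone
Product: 25 4-methoxy-2-pyranone (fully protected seco ester)
Conditions: Me2SO4, K2CO3, acetone, rt
Reagents that add atoms: dimethyl sulfate, COS(=O)(=O)OC
Why: O-Methylation of the acidic vinylogous carboxylic acid with dimethyl sulfate, which favours the 4-methoxy-2-pyranone over the 2-methoxy-4-pyranone; no N–H or free phenol is present to compete.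

Step 14
Reactants: 25 4-methoxy-2-pyranone
Product: 26 seco acid (free C2 carboxylic acid; both phenols free; C6–H; styryl cis to the C5 side chain)
Conditions: Bu4NF, THF, 0 °C to rt; HCl to pH 4
Reagents that add atoms: none
Why: Fluoride cleaves both aryl silyl ethers and fragments the 2-(trimethylsilyl)ethyl ester by β-elimination, so one operation should release the acid and both phenols without hydroxide or strong acid.

Step 15
Reactants: 26 seco acid
Product: 28 target (CNP0228336.2), via vinylogous quinone methide 27 (not isolated)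
Conditions: DDQ (1.0 equiv), MeCN, −20 to 0 °C
Reagents that add atoms: none
Why: Proposed new method: DDQ should remove two electrons, the C6–H and the phenolic proton from the 4-hydroxystyryl unit of 26 to give the vinylogous p-quinone methide 27, whose C6 terminus the carboxylic acid then attacks in a 1,8-addition that regenerates the phenol and the E-styrene. The closest known chemistry is the DDQ oxidation of 4-alkyl- and 4-propenylphenols to quinone methides and their capture by oxygen nucleophiles, including benzylic oxidative lactonisation; the vinylogous, intramolecular version at a tertiary cyclobutyl C–H has not been shown. Ring A closes by a 6-exo-trig attack of O1 on C6 of the exocyclic C6=C bond, whereas addition at the benzylic carbon would demand an eight-membered ring. The new quaternary centre C6 is controlled by C5, because the acrylic acid tether, held cis to C5 across C3=C4, can reach C6 only on its own face and gives the cis-fused bicycle, so the C6 configuration of 26 does not matter. The step needs chemoselectivity between the two phenols, and the substrate secures it: only the styryl phenol is conjugated to an abstractable C–H and it has the lower oxidation potential, whereas the 4-alkylphenol could only form a strained cyclobutylidene quinone methide; one equivalent of DDQ at low temperature is used and the product has no C6–H left.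

Compound list

1 | trans-3-(methoxycarbonyl)cyclobutane-1-carboxylic acid | OC(=O)[C@@H]1C[C@@H](C(=O)OC)C1 | starting material
2 | 2,3,5,6-tetrafluoro-4-(trifluoromethyl)aniline | Nc1c(F)c(F)c(C(F)(F)F)c(F)c1F | starting material
3 | trans-3-(methoxycarbonyl)cyclobutane-1-carbonyl chloride | ClC(=O)[C@@H]1C[C@@H](C(=O)OC)C1 | intermediate (not isolated)
4 | methyl trans-3-{[2,3,5,6-tetrafluoro-4-(trifluoromethyl)phenyl]carbamoyl}cyclobutane-1-carboxylate | O=C(Nc1c(F)c(F)c(C(F)(F)F)c(F)c1F)[C@@H]1C[C@@H](C(=O)OC)C1 | intermediate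
5 | 4-iodophenol | Oc1ccc(I)cc1 | starting material
6 | (4-iodophenoxy)tri(propan-2-yl)silane | CC(C)[Si](Oc1ccc(I)cc1)(C(C)C)C(C)C | intermediate
7 | C7-arylated amide (aryl cis to amide, ester trans) | O=C(Nc1c(F)c(F)c(C(F)(F)F)c(F)c1F)[C@@H]1[C@H](c2ccc(O[Si](C(C)C)(C(C)C)C(C)C)cc2)[C@@H](C(=O)OC)C1 | intermediate
8 | 4-hydroxybenzaldehyde | O=Cc1ccc(O)cc1 | starting material
9 | 4-[tri(propan-2-yl)silyloxy]benzaldehyde | O=Cc1ccc(O[Si](C(C)C)(C(C)C)C(C)C)cc1 | intermediate
10 | (E)-1-(2-iodoethenyl)-4-[tri(propan-2-yl)silyloxy]benzene | I/C=C/c1ccc(O[Si](C(C)C)(C(C)C)C(C)C)cc1 | intermediate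
11 | C6-alkenylated amide (C5 amide, C6 styryl, C7 aryl all cis; C8 ester trans) | O=C(Nc1c(F)c(F)c(C(F)(F)F)c(F)c1F)[C@@H]1[C@H](c2ccc(O[Si](C(C)C)(C(C)C)C(C)C)cc2)[C@@H](C(=O)OC)[C@@H]1/C=C/c1ccc(O[Si](C(C)C)(C(C)C)C(C)C)cc1 | intermediate
12 | N-Boc imide of 11 | CC(C)(C)OC(=O)N(c1c(F)c(F)c(C(F)(F)F)c(F)c1F)C(=O)[C@@H]1[C@H](c2ccc(O[Si](C(C)C)(C(C)C)C(C)C)cc2)[C@@H](C(=O)OC)[C@@H]1/C=C/c1ccc(O[Si](C(C)C)(C(C)C)C(C)C)cc1 | intermediate (not isolated)
13 | C5 peroxy acid | OOC(=O)[C@@H]1[C@H](c2ccc(O[Si](C(C)C)(C(C)C)C(C)C)cc2)[C@@H](C(=O)OC)[C@@H]1/C=C/c1ccc(O[Si](C(C)C)(C(C)C)C(C)C)cc1 | intermediate (not isolated)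
14 | C5 carboxylic acid | OC(=O)[C@@H]1[C@H](c2ccc(O[Si](C(C)C)(C(C)C)C(C)C)cc2)[C@@H](C(=O)OC)[C@@H]1/C=C/c1ccc(O[Si](C(C)C)(C(C)C)C(C)C)cc1 | intermediate
15 | acyl Meldrum's acid (enol form) | CC1(C)OC(=O)C(C(=O)O1)=C(O)[C@@H]1[C@H](c2ccc(O[Si](C(C)C)(C(C)C)C(C)C)cc2)[C@@H](C(=O)OC)[C@@H]1/C=C/c1ccc(O[Si](C(C)C)(C(C)C)C(C)C)cc1 | intermediate (not isolated)
16 | 2-(trimethylsilyl)ethyl β-keto ester | C[Si](C)(C)CCOC(=O)CC(=O)[C@@H]1[C@H](c2ccc(O[Si](C(C)C)(C(C)C)C(C)C)cc2)[C@@H](C(=O)OC)[C@@H]1/C=C/c1ccc(O[Si](C(C)C)(C(C)C)C(C)C)cc1 | intermediate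
17 | 2-(trimethylsilyl)ethyl (E)-3-methoxyacrylate | C[Si](C)(C)CCOC(=O)/C=C(/OC)[C@@H]1[C@H](c2ccc(O[Si](C(C)C)(C(C)C)C(C)C)cc2)[C@@H](C(=O)OC)[C@@H]1/C=C/c1ccc(O[Si](C(C)C)(C(C)C)C(C)C)cc1 | intermediate
18 | C8 carboxylic acid | C[Si](C)(C)CCOC(=O)/C=C(/OC)[C@@H]1[C@H](c2ccc(O[Si](C(C)C)(C(C)C)C(C)C)cc2)[C@@H](C(=O)O)[C@@H]1/C=C/c1ccc(O[Si](C(C)C)(C(C)C)C(C)C)cc1 | intermediate
19 | 2,2,6-trimethyl-4H-1,3-dioxin-4-one | CC1=CC(=O)OC(C)(C)O1 | starting material
20 | C8 acyl imidazole | C[Si](C)(C)CCOC(=O)/C=C(/OC)[C@@H]1[C@H](c2ccc(O[Si](C(C)C)(C(C)C)C(C)C)cc2)[C@@H](C(=O)n2ccnc2)[C@@H]1/C=C/c1ccc(O[Si](C(C)C)(C(C)C)C(C)C)cc1 | intermediate (not isolated)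
21 | lithium dienolate of 19 | [Li+].[O-]C1=CC(=C)OC(C)(C)O1 | intermediate (not isolated)
22 | keto-dioxinone | C[Si](C)(C)CCOC(=O)/C=C(/OC)[C@@H]1[C@H](c2ccc(O[Si](C(C)C)(C(C)C)C(C)C)cc2)[C@@H](C(=O)CC2=CC(=O)OC(C)(C)O2)[C@@H]1/C=C/c1ccc(O[Si](C(C)C)(C(C)C)C(C)C)cc1 | intermediate
23 | acylketene | C[Si](C)(C)CCOC(=O)/C=C(/OC)[C@@H]1[C@H](c2ccc(O[Si](C(C)C)(C(C)C)C(C)C)cc2)[C@@H](C(=O)CC(=O)C=C=O)[C@@H]1/C=C/c1ccc(O[Si](C(C)C)(C(C)C)C(C)C)cc1 | intermediate (not isolated)
24 | 4-hydroxy-2-pyranone | C[Si](C)(C)CCOC(=O)/C=C(/OC)[C@@H]1[C@H](c2ccc(O[Si](C(C)C)(C(C)C)C(C)C)cc2)[C@@H](c2cc(O)cc(=O)o2)[C@@H]1/C=C/c1ccc(O[Si](C(C)C)(C(C)C)C(C)C)cc1 | intermediate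
25 | 4-methoxy-2-pyranone (fully protected seco ester) | C[Si](C)(C)CCOC(=O)/C=C(/OC)[C@@H]1[C@H](c2ccc(O[Si](C(C)C)(C(C)C)C(C)C)cc2)[C@@H](c2cc(OC)cc(=O)o2)[C@@H]1/C=C/c1ccc(O[Si](C(C)C)(C(C)C)C(C)C)cc1 | intermediate
26 | seco acid (key-step precursor) | OC(=O)/C=C(/OC)[C@@H]1[C@H](c2ccc(O)cc2)[C@@H](c2cc(OC)cc(=O)o2)[C@@H]1/C=C/c1ccc(O)cc1 | intermediate
27 | vinylogous p-quinone methide (C6=C geometry undefined) | OC(=O)/C=C(/OC)[C@@H]1[C@H](c2ccc(O)cc2)[C@@H](c2cc(OC)cc(=O)o2)C1=CC=C1C=CC(=O)C=C1 | intermediate (not isolated)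
28 | target CNP0228336.2 (key-step product) | COC1=CC(=O)O[C@]2(/C=C/c3ccc(O)cc3)[C@H]1[C@H](c1ccc(O)cc1)[C@H]2c1cc(OC)cc(=O)o1 | target

Total step count: 15. Longest linear sequence: 12 steps (1 to 28 through steps 1, 3 and 6–15).

Steps most likely to fail

1. Step 15. The quinone methide may be captured intermolecularly or oligomerise instead of lactonising, the second phenol or the product may be oxidised, or the cyclobutane may open under the acidic oxidising conditions. The fallback gives up the oxidative closure and uses the known [2+2] photodimerisation of 6-styryl-4-methoxy-2-pyranones. It sets out from 9, which is condensed at the 6-methyl group of commercial 4-methoxy-6-methyl-2H-pyran-2-one (Mg(OMe)2, MeOH, reflux; aldol condensation) to give 4-methoxy-6-[(E)-2-{4-[tri(propan-2-yl)silyloxy]phenyl}ethenyl]-2H-pyran-2-one F1. HF·pyridine would then free 6-[(E)-2-(4-hydroxyphenyl)ethenyl]-4-methoxy-2H-pyran-2-one F2. Irradiation of F2 as a solid film at 350 nm should give, among the head-to-tail dimers known for this class, the adduct of the styryl bond of one molecule with the pyranone C5=C6 bond of the other. That adduct would be a racemate of 28 and ent-28 F3, so HPLC separation and resolution on a chiral stationary phase are needed to come back to the route at 28.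

2. Step 3. The ligand may discriminate the two enantiotopic methylene groups poorly, or double arylation may compete. The fallback sets out from 4 and 6 and runs the same C–H arylation with achiral N-acetylglycine as ligand to give racemic 7. The enantiomers are then separated by preparative chromatography on a chiral stationary phase; ent-7 F4 is discarded and the route is rejoined at 7.

3. Step 9. Acid may epimerise the congested C5 centre through enolisation toward the ring, or the Z enol ether, which cannot lactonise, may form. The fallback sets out from 16 and replaces the acid-catalysed orthoester reaction by enolate O-alkylation: 16 is converted with KN(SiMe3)2 and 18-crown-6 in THF/DMPU at −78 °C into its C3 enolate, which cannot be deprotonated at C5, and the free enolate is O-methylated with dimethyl sulfate. This is the known O-selective alkylation of β-keto ester enolates by hard electrophiles in dipolar aprotic media, which favours the E enol ether; the route is rejoined at 17.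

Further compounds
F1 | step 15 | 4-methoxy-6-[(E)-2-{4-[tri(propan-2-yl)silyloxy]phenyl}ethenyl]-2H-pyran-2-one | COc1cc(/C=C/c2ccc(O[Si](C(C)C)(C(C)C)C(C)C)cc2)oc(=O)c1
F2 | step 15 | 6-[(E)-2-(4-hydroxyphenyl)ethenyl]-4-methoxy-2H-pyran-2-one | COc1cc(/C=C/c2ccc(O)cc2)oc(=O)c1
F3 | step 15 | ent-28 | COC1=CC(=O)O[C@@]2(/C=C/c3ccc(O)cc3)[C@@H]1[C@@H](c1ccc(O)cc1)[C@@H]2c1cc(OC)cc(=O)o1
F4 | step 3 | ent-7 | O=C(Nc1c(F)c(F)c(C(F)(F)F)c(F)c1F)[C@H]1[C@@H](c2ccc(O[Si](C(C)C)(C(C)C)C(C)C)cc2)[C@H](C(=O)OC)C1
F0 | step 9 | none | none
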